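**Plan**

1. Lettering used throughout: ring A = Ca (quaternary, CH2OAc)–Cb–Cc(OAc)–Cd(OH)–Ce(Me2)–Cf; cage = Cf–Cg–Ch, Ca–Ci, Cf–Ck(OAc)–Cj(Me), with cyclopropane Ch–Ci–Cj.
2. Retrosynthetic cuts, in order: Cc–O/Cd–O (back to a Cc=Cd olefin); cyclopropane bond Ch–Cj; Ck–O (back to Ck–acetyl); Cf–Ck and Ci–Cj (Diels–Alder); Cf=Cg and Ch=Ci of a fused cyclopentadiene (back to a ring-A ketone at Cf and a vinyl group on Ca); Ca–Cb (ring A back to a cyclopentene).
3. Forward order: cyclopentenol by RCM, ring A by one-carbon ring expansion, cyclopentadiene on the Ca–Cf bond, bicyclo[2.2.1] core by cycloaddition, cyclopropane by carbene C–H insertion, cis-hydroxylation of ring A.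
4. Stereochemistry: Ca from a Sharpless epoxide, transferred by a stereospecific 1,2-shift; Cf, Ci, Cj, Ck from the cycloaddition (anti to CH2OSi, endo) and a retentive Baeyer–Villiger step; Ch by cage closure; Cc and Cd by trans-diaxial iodoacetoxylation followed by acetoxonium inversion.
5. Enabling feature: Ca is a quaternary ring-A carbon with two one-carbon arms next to Cf, and the ring-A oxygens at Cc/Cd mask an olefin lying opposite the Ca–Cf bond; ring A is therefore a cyclohex-3-enone in which Ca can be inserted between the carbinol carbon and either of the two equivalent CH2 groups of a mirror-symmetric cyclopent-3-en-1-ol.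

Key step: step 5

Remark: 13 is drawn as the epimer expected from attack anti to the silyloxymethyl group and 21 as the endo alcohol; both stereocentres are erased in the next steps, so the other epimers would serve equally.

**Route**

Step 1
Reactants: 1 methyl 2-(hydroxymethyl)prop-2-enoate; 2 allylmagnesium bromide
Product: 4 4-(3-hydroxyprop-1-en-2-yl)hepta-1,6-dien-4-ol, via dienone alkoxide 3 (not isolated)
Conditions: 2 (3.5 equiv), THF, −78 → 0 °C; aq NH4Cl
Reagents that add atoms: none
Why: Double Grignard addition to the ester after deprotonation of the hydroxyl; allyl Grignard reagents add 1,2 to enoates and enones through a six-membered transition state.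

Step 2
Reactants: 4
Product: 5 1-(3-hydroxyprop-1-en-2-yl)cyclopent-3-en-1-ol
Conditions: second-generation Grubbs-type Ru catalyst (2 mol%), CH2Cl2, 40 °C
Reagents that add atoms: none
Why: Ring-closing metathesis of the two allyl groups to the cyclopentene should be fast, and the 1,1-disubstituted olefin can only give a four-membered ring and stays out.

Step 3
Reactants: 5
Product: 6 1-[(2S)-2-(hydroxymethyl)oxiran-2-yl]cyclopent-3-en-1-ol
Conditions: Ti(OiPr)4, L-(+)-diethyl tartrate, t-BuOOH, 4 Å MS, CH2Cl2, −20 °C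
Reagents that add atoms: tert-butyl hydroperoxide, CC(C)(C)OO
Why: Sharpless asymmetric epoxidation of a 2-substituted primary allylic alcohol, in which the L-(+)-tartrate should deliver oxygen to the face that makes the quaternary oxirane carbon S, while the ring olefin (only homoallylic to the tertiary OH) is left alone.

Step 4
Reactants: 6
Product: 7 1-[(2R)-2-({[tert-butyl(diphenyl)silyl]oxy}methyl)oxiran-2-yl]cyclopent-3-en-1-ol
Conditions: TBDPSCl, imidazole, DMF, 0 °C
Reagents that add atoms: tert-butyl(chloro)diphenylsilane, CC(C)(C)[Si](Cl)(c1ccccc1)c1ccccc1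
Why: Selective silylation of the primary hydroxyl keeps the two CH2O arms on the oxirane carbon different, so that this carbon remains stereogenic after the shift (same spatial arrangement, descriptor changes to R).

Step 5
Reactants: 7
Product: 8 (6R)-6-({[tert-butyl(diphenyl)silyl]oxy}methyl)-6-(hydroxymethyl)cyclohex-3-en-1-one
Conditions: BF3·OEt2 (1.1 equiv), CH2Cl2, −78 → −40 °C; aq NaHCO3
Reagents that add atoms: none
Why: The Lewis acid binds the oxirane oxygen, the C–O bond at the fully substituted oxirane carbon (Ca) ionises, and the antiperiplanar ring C–C bond of the carbinol carbon (Cf) migrates in a concerted 1,2-shift while the carbinol becomes the ketone. The closest known reaction type is the semipinacol rearrangement of 2,3-epoxy alcohols, used for ring expansion of 1-(oxiranyl)cycloalkanols to 2-(hydroxymethyl)cycloalkanones. The six-membered ring is not closed by a cyclisation; it arises from the cyclopentene ring by insertion of Ca between Cf and one ring CH2 (ring expansion by one atom). Ca is the only new stereocentre and is formed with inversion at the oxirane carbon, so the Sharpless configuration is transferred to the quaternary centre. The step needs ionisation at the quaternary instead of the CH2 oxirane carbon and carbon shift instead of hydride shift; the tertiary, carbinol-flanked position and the oxygen-assisted migration should secure both. No regiochemical question arises because the two ring CH2 groups are equivalent, and a later drift of the β,γ-olefin into conjugation would be harmless (see step 8).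

Step 6
Reactants: 8
Product: 9 (1S)-1-({[tert-butyl(diphenyl)silyl]oxy}methyl)-6-oxocyclohex-3-ene-1-carbaldehyde
Conditions: Dess–Martin periodinane, NaHCO3, CH2Cl2, 0 °C → rt
Reagents that add atoms: none
Why: Dess–Martin oxidation of the neopentyl primary alcohol under non-basic conditions avoids retro-aldol loss of formaldehyde and silyl migration between the two arms.

Step 7
Reactants: 9
Product: 10 (6R)-6-({[tert-butyl(diphenyl)silyl]oxy}methyl)-6-ethenylcyclohex-3-en-1-one
Conditions: Ph3PCH3Br, KHMDS, THF, −78 → 0 °C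
Reagents that add atoms: methyltriphenylphosphonium bromide, C[P+](c1ccccc1)(c1ccccc1)c1ccccc1.[Br-]
Why: Wittig methylenation should take the aldehyde in preference to the α-quaternary ketone and turns the second arm into the vinyl group that carries Ci.

Step 8
Reactants: 10
Product: 12 (6R)-6-({[tert-butyl(diphenyl)silyl]oxy}methyl)-6-ethenyl-2,2-dimethylcyclohex-3-en-1-one, via monomethyl ketone 11 (not isolated)
Conditions: t-BuOK (3 equiv), MeI (6 equiv), THF/t-BuOH, 0 °C → rt
Reagents that add atoms: iodomethane, CI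
Why: Double α-alkylation of the extended dienolate, the only enolisable side of the ketone, installs the gem-dimethyl group at Ce and locks the olefin at Cc=Cd; the β,γ- and α,β-enone isomers give the same dienolate.

Step 9
Reactants: 12; 2 allylmagnesium bromide
Product: 13 (1S,6R)-6-({[tert-butyl(diphenyl)silyl]oxy}methyl)-6-ethenyl-2,2-dimethyl-1-(prop-2-en-1-yl)cyclohex-3-en-1-ol
Conditions: 2 (3 equiv), THF, 0 °C → rt
Reagents that add atoms: none
Why: Allyl Grignard reagents add through a cyclic SE2' transition state even to ketones flanked by two quaternary carbons, and attack anti to the bulky silyloxymethyl group should place allyl cis to vinyl.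

Step 10
Reactants: 13
Product: 14 (3aS,7aR)-7a-({[tert-butyl(diphenyl)silyl]oxy}methyl)-4,4-dimethyl-3,4,7,7a-tetrahydro-3aH-inden-3a-ol
Conditions: second-generation Grubbs-type Ru catalyst (5 mol%), CH2Cl2, 40 °C
Reagents that add atoms: none
Why: Ring-closing metathesis of the vinyl and allyl groups closes the five-membered ring (Ch=Ci), and the ring-A cyclohexene is inert to metathesis.

Step 11
Reactants: 14
Product: 16 (7aS)-7a-({[tert-butyl(diphenyl)silyl]oxy}methyl)-4,4-dimethyl-4,7-dihydro-7aH-indene, via chlorosulfite 15 (not isolated)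
Conditions: SOCl2, pyridine, CH2Cl2, −20 → 0 °C
Reagents that add atoms: none
Why: Base-mediated elimination of the tertiary chlorosulfite can only remove a hydrogen from Cg (both other neighbours are quaternary) and gives the conjugated 5,5-disubstituted cyclopentadiene, which cannot undergo 1,5-hydrogen shifts.

Step 12
Reactants: 16; 17 (E)-pent-3-en-2-one
Product: 18 1-[6-({[tert-butyl(diphenyl)silyl]oxy}methyl)-2,2,11-trimethyltricyclo[5.2.2.0^{1,6}]undeca-3,8-dien-10-yl]ethan-1-one (acetyl endo, i.e. syn to C8=C9; 11-methyl exo; CH2OSi syn to C8=C9)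
Conditions: 17 (3 equiv), EtAlCl2 (0.5 equiv), CH2Cl2, −78 → −20 °C
Reagents that add atoms: none
Why: Lewis-acid-catalysed Diels–Alder reaction in which the enone should add to the diene face anti to the silyloxymethyl group (sets Cf and Ci), with its β-carbon bonding to the unsubstituted diene terminus ("ortho" orientation) and the acetyl group endo (sets Ck), the E geometry then placing the methyl exo (sets Cj).

Step 13
Reactants: 18
Product: 19 6-({[tert-butyl(diphenyl)silyl]oxy}methyl)-2,2,11-trimethyltricyclo[5.2.2.0^{1,6}]undeca-3,8-dien-10-yl acetate (acetate endo)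
Conditions: Me3SiOOSiMe3 (3 equiv), SnCl4, trans-cyclohexane-1,2-diamine, 4 Å MS, CH2Cl2, −20 → 0 °C
Reagents that add atoms: bis(trimethylsilyl) peroxide, C[Si](C)(C)OO[Si](C)(C)C
Why: Baeyer–Villiger oxidation with a silyl peroxide under Lewis-acid activation, a variant that leaves C=C bonds untouched; the secondary cage carbon should migrate in preference to methyl with retention, giving the Ck acetate of the target.

Step 14
Reactants: 19
Product: 21 6-({[tert-butyl(diphenyl)silyl]oxy}methyl)-8-hydroxy-2,2,11-trimethyltricyclo[5.2.2.0^{1,6}]undec-3-en-10-yl acetate, via alkylborane 20 (not isolated)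
Conditions: 9-BBN (1.5 equiv), THF, 0 °C → rt; then NaBO3·4H2O, H2O, rt
Reagents that add atoms: sodium perborate, [Na+].[O-]OB(O)O
Why: Hydroboration–oxidation, in which 9-BBN should take the strained norbornene bond far faster than the hindered cyclohexene and place boron on Ch, away from the quaternary bridgehead and the endo acetate.

Step 15
Reactants: 21
Product: 22 6-({[tert-butyl(diphenyl)silyl]oxy}methyl)-2,2,11-trimethyl-8-oxotricyclo[5.2.2.0^{1,6}]undec-3-en-10-yl acetate
Conditions: Dess–Martin periodinane, NaHCO3, CH2Cl2, rt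
Reagents that add atoms: none
Why: Dess–Martin oxidation of the secondary alcohol gives the Ch ketone and removes the stereocentre made in step 14.

Step 16
Reactants: 22
Product: 26 tetracyclic acetate (skeleton of the target with a Cc=Cd double bond in ring A and CH2OTBDPS on Ca), via tosylhydrazone 23 (not isolated), via sodium hydrazonide 24 (not isolated), via diazoalkane 25 (not isolated)
Conditions: TsNHNH2, MeOH, rt; evaporate; NaH (1.05 equiv), THF, 0 °C; diglyme, 150 °C
Reagents that add atoms: none
Why: Aprotic Bamford–Stevens reaction, in which the 2-norbornylidene-type carbene at Ch should insert into the endo tertiary C–H bond of Cj (1,3-insertion, as in the conversion of bornanone hydrazones into tricyclenes), closing the cyclopropane and fixing Ch and Cj.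

Step 17
Reactants: 26
Product: 29 hydroxy diacetate silyl ether (target with CH2OTBDPS in place of CH2OAc), via iodo acetate 27 (not isolated), via acetoxonium ion 28 (not isolated)
Conditions: I2 (1.05 equiv), AgOAc (2.2 equiv), AcOH, rt; then AcOH/H2O, 90 °C
Reagents that add atoms: silver acetate, CC(=O)[O-].[Ag+]; water, O
Why: Woodward–Prévost cis-hydroxylation, in which the iodonium ion on the less hindered face is opened trans-diaxially by acetate at Cc (Cd is neopentyl), the acetate then displaces iodide at Cd with inversion, and hydrolysis of the cis-acetoxonium ion should leave the axial acetate on Cc and the equatorial hydroxyl on Cd, both on the face of the Ca arm.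

Step 18
Reactants: 29
Product: 30 primary alcohol (target lacking the acetyl group on the Ca–CH2O arm)
Conditions: HF·pyridine, THF/pyridine, 0 °C → rt
Reagents that add atoms: none
Why: Fluoride cleavage of the silyl ether under mildly acidic buffering should avoid acetyl migration from the Cc oxygen to the neighbouring hydroxyls.

Step 19
Reactants: 30
Product: 31 CNP0197219.1 (target)
Conditions: AcCl (1.1 equiv), 2,4,6-collidine, CH2Cl2, −78 °C
Reagents that add atoms: acetyl chloride, CC(=O)Cl
Why: Low-temperature acylation should select the primary hydroxyl over the secondary Cd hydroxyl, which is flanked by the gem-dimethyl carbon and the axial acetate.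

**Compound list**

1 | methyl 2-(hydroxymethyl)prop-2-enoate | COC(=O)C(=C)CO | starting material
2 | allylmagnesium bromide | C=CC[Mg]Br | starting material
3 | 2-(hydroxymethyl)hexa-1,5-dien-3-one (present as its bromomagnesium alkoxide) | OCC(=C)C(=O)CC=C | intermediate
4 | 4-(3-hydroxyprop-1-en-2-yl)hepta-1,6-dien-4-ol | OCC(=C)C(O)(CC=C)CC=C | intermediate
5 | 1-(3-hydroxyprop-1-en-2-yl)cyclopent-3-en-1-ol | OCC(=C)C1(O)CC=CC1 | intermediate
6 | 1-[(2S)-2-(hydroxymethyl)oxiran-2-yl]cyclopent-3-en-1-ol | OC[C@]1(CO1)C2(O)CC=CC2 | intermediate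
7 | 1-[(2R)-2-({[tert-butyl(diphenyl)silyl]oxy}methyl)oxiran-2-yl]cyclopent-3-en-1-ol | OC1(CC=CC1)[C@]2(CO[Si](c3ccccc3)(c4ccccc4)C(C)(C)C)CO2 | intermediate
8 | (6R)-6-({[tert-butyl(diphenyl)silyl]oxy}methyl)-6-(hydroxymethyl)cyclohex-3-en-1-one | O=C1CC=CC[C@@]1(CO)CO[Si](c2ccccc2)(c3ccccc3)C(C)(C)C | intermediate
9 | (1S)-1-({[tert-butyl(diphenyl)silyl]oxy}methyl)-6-oxocyclohex-3-ene-1-carbaldehyde | O=C1CC=CC[C@@]1(C=O)CO[Si](c2ccccc2)(c3ccccc3)C(C)(C)C | intermediate
10 | (6R)-6-({[tert-butyl(diphenyl)silyl]oxy}methyl)-6-ethenylcyclohex-3-en-1-one | O=C1CC=CC[C@@]1(C=C)CO[Si](c2ccccc2)(c3ccccc3)C(C)(C)C | intermediate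
11 | (6R)-6-({[tert-butyl(diphenyl)silyl]oxy}methyl)-6-ethenyl-2-methylcyclohex-3-en-1-one (C-2 epimers) | O=C1C(C)C=CC[C@@]1(C=C)CO[Si](c2ccccc2)(c3ccccc3)C(C)(C)C | intermediate
12 | (6R)-6-({[tert-butyl(diphenyl)silyl]oxy}methyl)-6-ethenyl-2,2-dimethylcyclohex-3-en-1-one | O=C1C(C)(C)C=CC[C@@]1(C=C)CO[Si](c2ccccc2)(c3ccccc3)C(C)(C)C | intermediate
13 | (1S,6R)-6-({[tert-butyl(diphenyl)silyl]oxy}methyl)-6-ethenyl-2,2-dimethyl-1-(prop-2-en-1-yl)cyclohex-3-en-1-ol | C=CC[C@]1(O)C(C)(C)C=CC[C@@]1(C=C)CO[Si](c2ccccc2)(c3ccccc3)C(C)(C)C | intermediate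
14 | (3aS,7aR)-7a-({[tert-butyl(diphenyl)silyl]oxy}methyl)-4,4-dimethyl-3,4,7,7a-tetrahydro-3aH-inden-3a-ol | O[C@]12CC=C[C@@]1(CO[Si](c3ccccc3)(c4ccccc4)C(C)(C)C)CC=CC2(C)C | intermediate
15 | chlorosulfite ester of 14 | O=S(Cl)O[C@]12CC=C[C@@]1(CO[Si](c3ccccc3)(c4ccccc4)C(C)(C)C)CC=CC2(C)C | intermediate
16 | (7aS)-7a-({[tert-butyl(diphenyl)silyl]oxy}methyl)-4,4-dimethyl-4,7-dihydro-7aH-indene | CC1(C)C=CC[C@]2(CO[Si](c3ccccc3)(c4ccccc4)C(C)(C)C)C=CC=C12 | intermediate
17 | (E)-pent-3-en-2-one | C/C=C/C(C)=O | starting material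
18 | 1-[6-({[tert-butyl(diphenyl)silyl]oxy}methyl)-2,2,11-trimethyltricyclo[5.2.2.0^{1,6}]undeca-3,8-dien-10-yl]ethan-1-one (endo-acetyl, exo-methyl) | CC(C)(C)[Si](OC[C@]12CC=CC(C)(C)[C@]13C=C[C@H]2[C@H](C)[C@H]3C(C)=O)(c4ccccc4)c5ccccc5 | intermediate
19 | 6-({[tert-butyl(diphenyl)silyl]oxy}methyl)-2,2,11-trimethyltricyclo[5.2.2.0^{1,6}]undeca-3,8-dien-10-yl acetate (endo-acetate) | CC(C)(C)[Si](OC[C@]12CC=CC(C)(C)[C@]13C=C[C@H]2[C@H](C)[C@H]3OC(C)=O)(c4ccccc4)c5ccccc5 | intermediate
20 | B-alkyl-9-borabicyclo[3.3.1]nonane adduct of 19 (boron on C-8) | CC(C)(C)[Si](OC[C@]12CC=CC(C)(C)[C@]13C[C@@H](B6C7CCCC6CCC7)[C@H]2[C@H](C)[C@H]3OC(C)=O)(c4ccccc4)c5ccccc5 | intermediate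
21 | 6-({[tert-butyl(diphenyl)silyl]oxy}methyl)-8-hydroxy-2,2,11-trimethyltricyclo[5.2.2.0^{1,6}]undec-3-en-10-yl acetate | CC(C)(C)[Si](OC[C@]12CC=CC(C)(C)[C@]13C[C@@H](O)[C@H]2[C@H](C)[C@H]3OC(C)=O)(c4ccccc4)c5ccccc5 | intermediate
22 | 6-({[tert-butyl(diphenyl)silyl]oxy}methyl)-2,2,11-trimethyl-8-oxotricyclo[5.2.2.0^{1,6}]undec-3-en-10-yl acetate | CC(C)(C)[Si](OC[C@]12CC=CC(C)(C)[C@]13CC(=O)[C@H]2[C@H](C)[C@H]3OC(C)=O)(c4ccccc4)c5ccccc5 | intermediate
23 | 4-methylbenzenesulfonylhydrazone of 22 | CC(C)(C)[Si](OC[C@]12CC=CC(C)(C)[C@]13CC(=NNS(=O)(=O)c6ccc(C)cc6)[C@H]2[C@H](C)[C@H]3OC(C)=O)(c4ccccc4)c5ccccc5 | intermediate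
24 | sodium salt of 23 | [Na+].CC(C)(C)[Si](OC[C@]12CC=CC(C)(C)[C@]13CC(=N[N-]S(=O)(=O)c6ccc(C)cc6)[C@H]2[C@H](C)[C@H]3OC(C)=O)(c4ccccc4)c5ccccc5 | intermediate
25 | 8-diazo compound derived from 22 | CC(C)(C)[Si](OC[C@]12CC=CC(C)(C)[C@]13CC(=[N+]=[N-])[C@H]2[C@H](C)[C@H]3OC(C)=O)(c4ccccc4)c5ccccc5 | intermediate
26 | tetracyclic acetate: target skeleton with Cc=Cd double bond and CH2OTBDPS on Ca | CC(C)(C)[Si](OC[C@]12CC=CC(C)(C)[C@]13C[C@@H]1[C@H]2[C@]1(C)[C@H]3OC(C)=O)(c4ccccc4)c5ccccc5 | intermediate
27 | trans-diaxial iodo acetate of 26 (acetate on Cc, iodide on Cd) | CC(C)(C)[Si](OC[C@]12C[C@H](OC(C)=O)[C@@H](I)C(C)(C)[C@]13C[C@@H]1[C@H]2[C@]1(C)[C@H]3OC(C)=O)(c4ccccc4)c5ccccc5 | intermediate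
28 | cis-fused 2-methyl-1,3-dioxolan-2-ylium ion across Cc/Cd, acetate salt | CC(C)(C)[Si](OC[C@]12C[C@@H]6OC(C)=[O+][C@@H]6C(C)(C)[C@]13C[C@@H]1[C@H]2[C@]1(C)[C@H]3OC(C)=O)(c4ccccc4)c5ccccc5.CC(=O)[O-] | intermediate
29 | target with CH2OTBDPS in place of CH2OAc | CC(C)(C)[Si](OC[C@]12C[C@H](OC(C)=O)[C@H](O)C(C)(C)[C@]13C[C@@H]1[C@H]2[C@]1(C)[C@H]3OC(C)=O)(c4ccccc4)c5ccccc5 | intermediate
30 | target with free CH2OH on Ca | OC[C@]12C[C@H](OC(C)=O)[C@H](O)C(C)(C)[C@]13C[C@@H]1[C@H]2[C@]1(C)[C@H]3OC(C)=O | intermediate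
31 | CNP0197219.1 | CC(=O)OC[C@]12C[C@H](OC(C)=O)[C@H](O)C(C)(C)[C@]13C[C@@H]1[C@H]2[C@]1(C)[C@H]3OC(C)=O | target

**Step count and risks**

Total step count: 19. Longest linear sequence: 19 steps (fully linear from 1).

The three steps most likely to fail:

Step 12. The new bond at Cf joins a diene terminus flanked by two quaternary carbons, so the cycloaddition may be too slow, and the higher temperature then needed could erode endo and facial selectivity. The fallback sets out from 16 and uses the smaller, more electrophilic (E)-but-2-enal under Lewis-acid or secondary-amine (iminium) activation, which should give the endo aldehyde adduct F1. Addition of methylmagnesium bromide gives the secondary carbinol F2 (epimers at the carbinol carbon), and Dess–Martin oxidation returns to the route at 18.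

Step 13. Oxygen may be transferred to the strained C8=C9 bond instead of the ketone, migration at the hindered methyl ketone may be sluggish, or the Lewis acid may trigger skeletal shifts of the norbornene. The fallback avoids the acyl-to-oxygen exchange altogether. It sets out from 16 and uses (E)-prop-1-enylboronic acid pinacol ester as dienophile (toluene, 120 °C), giving after separation the endo boronate F3. Stereoretentive oxidation of the C–B bond with sodium perborate gives the endo alcohol F4, and acetylation (Ac2O, DMAP) returns to the route at 19.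

Step 17. Acetate may fail to reach Cc on the face that carries the two axial groups, the silyloxymethyl oxygen may capture the iodonium ion, or iodide departure from neopentyl Cd may be accompanied by a methyl shift. The fallback sets out from 26. Epoxidation with mCPBA on the less hindered face gives the epoxide F5. Trans-diaxial opening with acetic acid and sodium acetate gives the hydroxy acetate F6, with the acetate on Cc on the required face and the Cd hydroxyl on the wrong one. Dess–Martin oxidation gives the acetoxy ketone F7, and reduction with NaBH4/CeCl3 at −78 °C (axial hydride delivery, equatorial alcohol) returns to the route at 29.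

Further compounds
F1 | step 12 | 6-({[tert-butyl(diphenyl)silyl]oxy}methyl)-2,2,11-trimethyltricyclo[5.2.2.0^{1,6}]undeca-3,8-diene-10-carbaldehyde (endo) | CC(C)(C)[Si](OC[C@]12CC=CC(C)(C)[C@]13C=C[C@H]2[C@H](C)[C@H]3C=O)(c4ccccc4)c5ccccc5
F2 | step 12 | 1-[6-({[tert-butyl(diphenyl)silyl]oxy}methyl)-2,2,11-trimethyltricyclo[5.2.2.0^{1,6}]undeca-3,8-dien-10-yl]ethan-1-ol (carbinol epimers) | CC(C)(C)[Si](OC[C@]12CC=CC(C)(C)[C@]13C=C[C@H]2[C@H](C)[C@H]3C(C)O)(c4ccccc4)c5ccccc5
F3 | step 13 | endo pinacol boronate at C-10 of the tricyclic diene | CC(C)(C)[Si](OC[C@]12CC=CC(C)(C)[C@]13C=C[C@H]2[C@H](C)[C@H]3B6OC(C)(C)C(C)(C)O6)(c4ccccc4)c5ccccc5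
F4 | step 13 | 6-({[tert-butyl(diphenyl)silyl]oxy}methyl)-2,2,11-trimethyltricyclo[5.2.2.0^{1,6}]undeca-3,8-dien-10-ol (endo) | CC(C)(C)[Si](OC[C@]12CC=CC(C)(C)[C@]13C=C[C@H]2[C@H](C)[C@H]3O)(c4ccccc4)c5ccccc5
F5 | step 17 | Cc/Cd epoxide of 26 on the face anti to the Ca arm | CC(C)(C)[Si](OC[C@]12C[C@H]6O[C@H]6C(C)(C)[C@]13C[C@@H]1[C@H]2[C@]1(C)[C@H]3OC(C)=O)(c4ccccc4)c5ccccc5
F6 | step 17 | trans-diaxial hydroxy acetate (Cd epimer of 29) | CC(C)(C)[Si](OC[C@]12C[C@H](OC(C)=O)[C@@H](O)C(C)(C)[C@]13C[C@@H]1[C@H]2[C@]1(C)[C@H]3OC(C)=O)(c4ccccc4)c5ccccc5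
F7 | step 17 | Cd ketone bearing the Cc acetate | CC(C)(C)[Si](OC[C@]12C[C@H](OC(C)=O)C(=O)C(C)(C)[C@]13C[C@@H]1[C@H]2[C@]1(C)[C@H]3OC(C)=O)(c4ccccc4)c5ccccc5
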